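The readings are simulated from invented constants, noise included.

Read the straight stretch before fitting anything, the chair told the meeting on the flask, which runs the racemate under the gas and catalyst of ash and maple.

| setting | ash | maple | flask |
|---|---|---|---|
| left-handed substrate | 0.0013 M | 0.0030 M | 0.0020 M |
| right-handed substrate | 0.0013 M | 0.0030 M | 0.0020 M |
| gas | 0.90 mM (held) | 0.90 mM (held) | 0.90 mM (held) |
| free catalyst | 20 µM | 20 µM | 20 µM |
| remark | run made earlier | run made earlier |  |
| time |  |  | 25 min |

- ash (time / min: right-handed substrate / %, left-handed substrate / %, left-handed product / %): 1.50: 50.2, 31.3, 21.0; 5.00: 48.5, 0, 50.4; 8.00: 47.4, 0.5, 49.1; 15.0: 48.4, 0.8, 50.1; 20.0: 47.8, 2.4, 50.2; 25.0: 47.5, 0, 51.1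
- maple (time / min: right-handed substrate / %, left-handed substrate / %, left-handed product / %): 2.00: 49.3, 35.0, 12.5; 3.00: 48.6, 29.3, 21.0; 6.00: 47.4, 8.0, 41.3; 10.0: 48.7, 0.7, 49.2; 15.0: 47.7, 0, 51.6; 25.0: 48.5, 0.1, 48.6

(each reading ± 1 percentage point)

1. whether the excess of right-handed substrate over left-handed substrate among what is left of the two reaches 95% by 25 min (yes / no)
2. the highest excess of right-handed substrate over left-handed substrate among what is left of the two up to 25 min

- free catalyst is single-handed; left-handed substrate and right-handed substrate are mirror images of each other, charged as a racemate, each of them at the stated concentration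
- at the start none of the gas is in solution

The first speaker reported that in maple the left-handed product climbed nearly straight from 12.5% at 2.00 min to 41.3% at 6.00 min, which he read as a rate that hardly follows the left-handed substrate (zero order in it). The readings are percent of the two substrates charged together, and maple's left-handed charge is half of that, so counted against this charge the climb is 0.144 min⁻¹.

The secretary added her own reckoning, the clearing time: a flask's left-handed charge over that rate, at this gas and catalyst. Maple's is 6.94 min. The flask holds 66.7% of maple's charge, so its clearing time is 4.63 min.

A second speaker tried it on ash, whose clearing time comes out at 3.01 min; ash read 31.3% left at 1.50 min and 0% at 5.00 min, on either side of it. He asked whether the catalyst would last, and the first speaker answered that maple, with a larger charge than the flask, read 0.7% left at 10.0 min.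

The forecast was entered as yes and 99.5%, with the left-handed substrate gone in about 5 to 7 min against the secretary's 4.63 min: “The excess should therefore reach about 99–100% and hold.”

The flask gives yes and 99.6%.

    reagent + catalyst intermediate B → free catalyst + right-handed product (k = 428 M⁻¹ s⁻¹)
    reagent + catalyst intermediate A → free catalyst + left-handed product (k = 2290 M⁻¹ s⁻¹)
    gas ⇌ reagent, rate k3*(csat - [reagent]) (kL = 0.0118 s⁻¹)
    free catalyst + right-handed substrate ⇌ catalyst intermediate B (K = 150 M⁻¹, k = 6220 M⁻¹ s⁻¹)
    reagent + free catalyst → spent catalyst (k = 25.2 M⁻¹ s⁻¹)
    free catalyst + left-handed substrate ⇌ catalyst intermediate A (K = 3600 M⁻¹, k = 1.23 × 10⁵ M⁻¹ s⁻¹)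

In the flask the left-handed substrate stood at 24.7% of the two substrates charged at 2.50 min, with catalyst intermediate A, the resting state, at 65.1% of the catalyst, and the wanted excess came at 5.78 min, which is 1.25 times the clearing time and still inside the 25 min allowed. Spent catalyst stood at 99.9% by 12.5 min, and at 25.0 min the flask held 0.0969% left-handed substrate against 47.5% right-handed substrate, with 2.47% right-handed product, an excess of 99.6%.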